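A direct plan would close ring C last: the C-prenylated, MOM-protected acetophenone A1 would be condensed with aldehyde A2 to chalcone A3, whose 2'-OH would add to the enone to give racemic flavanone A4, to be resolved and deprotected.
Its weakest steps would be: (a) the oxa-Michael ring closure, which would form C2 reversibly and without control; (b) the resolution of A4, which would discard at least half of the most advanced material; (c) the three-step making of the C-prenyl group of A1 (O-propargylation, semihydrogenation, Claisen shift), which would add length and a protecting group for one C–C bond.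

The route rests on disconnecting the C2–C1' bond, so that ring B is joined last to a flat, achiral chromone in which rings A and C are already fused. The key step, a rhodium-catalysed enantioselective 1,4-addition of an arylboronic acid to the vinylogous ester O1–C2=C3–C4=O, forms that bond and the only stereocentre, C2, under catalyst control with all material funnelled to one enantiomer; no reversible racemic ring closure and no resolution remain. The 5-O-prenyl ether protects the peri-hydroxyl during this step and then delivers the prenyl group to C8, para to O5, by a domino Claisen–Cope shift, which replaces the three-step allyl ether preparation.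

Key step: step 3

Remark: the sense of induction of the (S)-bisphosphine is assumed from its behaviour with cyclic enones (same enantioface of the C=C bond); if a model run showed the opposite sense, the (R)-ligand would be used without other change.

Step 1
Reactants: 1 1-(2,6-dihydroxy-4-methoxyphenyl)ethanone
Product: 3 5-hydroxy-7-methoxy-4H-chromen-4-one, via enaminone 2 (not isolated)
Conditions: Me2NCH(OMe)2 (2 equiv), toluene, 85 °C; evaporate; AcOH, 90 °C
Reagents that add atoms: N,N-dimethylformamide dimethyl acetal, COC(OC)N(C)C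
Why: Enaminone route to chromones: the methyl ketone condenses with the amide acetal, and acid then drives a 6-endo addition–elimination of a phenolic OH at the β-carbon with loss of dimethylamine, giving one product because the two OH groups of 1 are equivalent, so ring C is closed before ring B exists.

Step 2
Reactants: 3 5-hydroxy-7-methoxy-4H-chromen-4-one
Product: 4 7-methoxy-5-[(3-methylbut-2-en-1-yl)oxy]-4H-chromen-4-one
Conditions: prenyl bromide (1.5 equiv), K2CO3 (3 equiv), DMF, 60 °C
Reagents that add atoms: 1-bromo-3-methylbut-2-ene (prenyl bromide), CC(C)=CCBr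
Why: Williamson ether synthesis: carbonate in warm DMF deprotonates the hydrogen-bonded 5-OH, the only hydroxyl present, and SN2 attack on the primary allylic bromide should give the O-prenyl ether that serves as protecting group in step 3 and as prenyl source in step 4.

Step 3
Reactants: 4 7-methoxy-5-[(3-methylbut-2-en-1-yl)oxy]-4H-chromen-4-one; 5 [4-[(tert-butyldimethylsilyl)oxy]phenyl]boronic acid
Product: 6 (2S)-2-[4-[(tert-butyldimethylsilyl)oxy]phenyl]-7-methoxy-5-[(3-methylbut-2-en-1-yl)oxy]-2,3-dihydro-4H-chromen-4-one
Conditions: [RhCl(C2H4)2]2 (1.5 mol %), (S)-MeO-F12-BIPHEP [(S)-(6,6'-dimethoxybiphenyl-2,2'-diyl)bis[bis(3,4,5-trifluorophenyl)phosphane]] (3.3 mol %), aq KOH (6 mol %), 5 (2.5 equiv), toluene/H2O (10:1), 30 °C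
Reagents that add atoms: none
Why: Hayashi–Miyaura-type asymmetric 1,4-addition: the Rh–OH complex of the bisphosphine transmetalates with 5 to an aryl–rhodium species, the C2=C3 bond of the vinylogous ester inserts into Rh–Ar with the aryl going to C2, and water protonates the resulting oxa-π-allyl rhodium enolate at C3, returning Rh–OH. The closest known reaction type is the rhodium/chiral bisphosphine (or chiral diene) 1,4-addition of arylboronic acids to chromones. No ring is closed, since rings A and C are already fused in 4 and the step only appends ring B. C2 is the one new stereocentre and is set by the ligand: the twofold-symmetric (S)-bisphosphine should let the chromone bind with its benzo-fused carbonyl side away from the pseudo-equatorial P-aryl groups, so that the aryl is delivered to the Re face of C2, which gives (2S). The step needs 1,4- over 1,2-addition and no retro-oxa-Michael opening of the product; the peri 5-O-prenyl group shields C4=O, and the electron-poor ligand should allow turnover at 30 °C with only catalytic hydroxide, under which the flavanone should stay closed. The substrate has no free OH that could chelate rhodium, and the trisubstituted, unactivated alkene of the prenyl ether should not insert into Rh–Ar.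

Step 4
Reactants: 6 (2S)-2-[4-[(tert-butyldimethylsilyl)oxy]phenyl]-7-methoxy-5-[(3-methylbut-2-en-1-yl)oxy]-2,3-dihydro-4H-chromen-4-one
Product: 9 (2S)-2-[4-[(tert-butyldimethylsilyl)oxy]phenyl]-5-hydroxy-7-methoxy-8-(3-methylbut-2-en-1-yl)-2,3-dihydro-4H-chromen-4-one, via C6-dienone 7 (not isolated), via C8-dienone 8 (not isolated)
Conditions: Eu(fod)3 [tris(6,6,7,7,8,8,8-heptafluoro-2,2-dimethyloctane-3,5-dionato)europium] (10 mol %), NaHCO3 (1 equiv), PhCl, 80 °C
Reagents that add atoms: none
Why: Domino aromatic Claisen–Cope rearrangement accelerated by the oxophilic Lewis acid bound at C4=O/O5: the first [3,3] shift can only go to C6 (C4a is substituted) and gives the 1,1-dimethylallyl dienone 7, whose crowded quaternary carbon should relax by a second [3,3] shift to C8, restoring a normal prenyl group para to O5, and tautomerisation of 8 gives the chelated 5-OH phenol; the transient sp3 centres at C6 and C8 vanish on aromatisation, C2 takes no part, and NaHCO3 keeps out acid that could ionise the ether.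

Step 5
Reactants: 9 (2S)-2-[4-[(tert-butyldimethylsilyl)oxy]phenyl]-5-hydroxy-7-methoxy-8-(3-methylbut-2-en-1-yl)-2,3-dihydro-4H-chromen-4-one
Product: 10 (2S)-5-hydroxy-2-(4-hydroxyphenyl)-7-methoxy-8-(3-methylbut-2-en-1-yl)-2,3-dihydro-4H-chromen-4-one (Mundulea flavanone B)
Conditions: KHF2 (2.5 equiv), MeOH, rt
Reagents that add atoms: none
Why: Fluoride-induced cleavage of the aryl silyl ether with weakly acidic bifluoride, selective for phenolic TBS groups; no phenoxide base is generated, so the flavanone should not open to the chalcone and C2 should keep its configuration, and the prenyl group, which has no free ortho-OH, is inert.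

Compound list
1 | 1-(2,6-dihydroxy-4-methoxyphenyl)ethanone | CC(=O)c1c(O)cc(OC)cc1O | starting material
2 | (E)-1-(2,6-dihydroxy-4-methoxyphenyl)-3-(dimethylamino)prop-2-en-1-one (not isolated) | CN(C)/C=C/C(=O)c1c(O)cc(OC)cc1O | intermediate
3 | 5-hydroxy-7-methoxy-4H-chromen-4-one | O=c1ccoc2cc(OC)cc(O)c12 | intermediate
4 | 7-methoxy-5-[(3-methylbut-2-en-1-yl)oxy]-4H-chromen-4-one | O=c1ccoc2cc(OC)cc(OCC=C(C)C)c12 | intermediate
5 | [4-[(tert-butyldimethylsilyl)oxy]phenyl]boronic acid | CC(C)(C)[Si](C)(C)Oc1ccc(B(O)O)cc1 | starting material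
6 | (2S)-2-[4-[(tert-butyldimethylsilyl)oxy]phenyl]-7-methoxy-5-[(3-methylbut-2-en-1-yl)oxy]-2,3-dihydro-4H-chromen-4-one | COc1cc(OCC=C(C)C)c2c(c1)O[C@H](c1ccc(O[Si](C)(C)C(C)(C)C)cc1)CC2=O | intermediate
7 | (2S)-2-[4-[(tert-butyldimethylsilyl)oxy]phenyl]-7-methoxy-6-(2-methylbut-3-en-2-yl)-2,3-dihydro-4H-chromene-4,5(6H)-dione (C6 epimers, not isolated) | COC1=CC2=C(C(=O)C1C(C)(C)C=C)C(=O)C[C@@H](c1ccc(O[Si](C)(C)C(C)(C)C)cc1)O2 | intermediate
8 | (2S)-2-[4-[(tert-butyldimethylsilyl)oxy]phenyl]-7-methoxy-8-(3-methylbut-2-en-1-yl)-2,3-dihydro-4H-chromene-4,5(8H)-dione (C8 epimers, not isolated) | COC1=CC(=O)C2=C(C1CC=C(C)C)O[C@H](c1ccc(O[Si](C)(C)C(C)(C)C)cc1)CC2=O | intermediate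
9 | (2S)-2-[4-[(tert-butyldimethylsilyl)oxy]phenyl]-5-hydroxy-7-methoxy-8-(3-methylbut-2-en-1-yl)-2,3-dihydro-4H-chromen-4-one | COc1cc(O)c2c(c1CC=C(C)C)O[C@H](c1ccc(O[Si](C)(C)C(C)(C)C)cc1)CC2=O | intermediate
10 | (2S)-5-hydroxy-2-(4-hydroxyphenyl)-7-methoxy-8-(3-methylbut-2-en-1-yl)-2,3-dihydro-4H-chromen-4-one (Mundulea flavanone B) | COc1cc(O)c2c(c1CC=C(C)C)O[C@H](c1ccc(O)cc1)CC2=O | target

Total step count: 5. Longest linear sequence: 5 steps (1 to 10); boronic acid 5 is a purchased building block.

Steps most likely to fail

Step 3 (key step). Insertion into the electron-rich 5,7-dialkoxy vinylogous ester may be slower than protodeboronation of the electron-rich boronic acid, and hydroxide-induced ring opening of the product may erode the enantiomeric purity. The fallback reverses the order of the two late events and changes the catalytic manifold. It sets out from 4, which would be rearranged first (Eu(fod)3, PhCl, 85 °C, or neat PhNEt2 at 190 °C, no stereocentre being at risk) to 5-hydroxy-7-methoxy-8-(3-methylbut-2-en-1-yl)-4H-chromen-4-one F1. The C4=O of F1 is activated by the hydrogen-bonded 5-OH, and 5 would be added under base-free cationic divalent-palladium catalysis: Pd(OCOCF3)2 (5 mol %), (R)-t-BuPyOx [(R)-4-tert-butyl-2-(pyridin-2-yl)-4,5-dihydro-1,3-oxazole, the antipode expected by analogy with cyclic enones to add the aryl to the Re face of C2] (6 mol %), NH4PF6 (30 mol %), H2O (5 equiv), ClCH2CH2Cl, 60 °C. The fallback returns to the route at 9.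

Step 4. Tautomerisation of dienone 7 may outrun the second shift and leave the 6-(1,1-dimethylallyl) isomer, the ether may ionise with loss of the prenyl group, or Lewis-acid-assisted ring opening may erode C2. The fallback makes the C8–C bond by cross-coupling instead of a sigmatropic shift and sets out from 3.
- Protection (NaH, MOMCl, DMF, 0 °C) would give 7-methoxy-5-(methoxymethoxy)-4H-chromen-4-one F2.
- Iodination (N-iodosuccinimide, MeCN, rt) should go para to the alkylated O5 and give 8-iodo-7-methoxy-5-(methoxymethoxy)-4H-chromen-4-one F3.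
- Stille coupling with tributyl(3-methylbut-2-en-1-yl)stannane (Pd(PPh3)4, DMF, 90 °C) would give 7-methoxy-5-(methoxymethoxy)-8-(3-methylbut-2-en-1-yl)-4H-chromen-4-one F4.
- 1,4-Addition of 5 under the conditions of step 3 would give (2S)-2-[4-[(tert-butyldimethylsilyl)oxy]phenyl]-7-methoxy-5-(methoxymethoxy)-8-(3-methylbut-2-en-1-yl)-2,3-dihydro-4H-chromen-4-one F5.
- Methanolic HCl (from AcCl in MeOH, 40 °C) would remove both the MOM and the silyl group, and the fallback returns to the route at 10.

Step 1. The amide acetal may O-methylate the two acidic phenols, or condensation of the doubly hydrogen-bonded ketone may stall. The fallback masks one hydroxyl before ring C is built, so that a classical mono-phenol enters the chromone synthesis, and it sets out from 1. Mono-O-prenylation (prenyl bromide 1.05 equiv, K2CO3, acetone, reflux; the second OH stays chelated) would give 1-[2-hydroxy-4-methoxy-6-[(3-methylbut-2-en-1-yl)oxy]phenyl]ethanone F6. Me2NCH(OMe)2 would convert F6 into (E)-3-(dimethylamino)-1-[2-hydroxy-4-methoxy-6-[(3-methylbut-2-en-1-yl)oxy]phenyl]prop-2-en-1-one F7, which dilute HCl in CH2Cl2 at rt should cyclise. The fallback returns to the route at 4, so step 2 is no longer needed.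

Further compounds
F1 | step 3 | 5-hydroxy-7-methoxy-8-(3-methylbut-2-en-1-yl)-4H-chromen-4-one | O=c1ccoc2c(CC=C(C)C)c(OC)cc(O)c12
F2 | step 4 | 7-methoxy-5-(methoxymethoxy)-4H-chromen-4-one | COCOc1cc(OC)cc2occc(=O)c12
F3 | step 4 | 8-iodo-7-methoxy-5-(methoxymethoxy)-4H-chromen-4-one | COCOc1cc(OC)c(I)c2occc(=O)c12
F4 | step 4 | 7-methoxy-5-(methoxymethoxy)-8-(3-methylbut-2-en-1-yl)-4H-chromen-4-one | COCOc1cc(OC)c(CC=C(C)C)c2occc(=O)c12
F5 | step 4 | (2S)-2-[4-[(tert-butyldimethylsilyl)oxy]phenyl]-7-methoxy-5-(methoxymethoxy)-8-(3-methylbut-2-en-1-yl)-2,3-dihydro-4H-chromen-4-one | COc1cc(OCOC)c2c(c1CC=C(C)C)O[C@H](c1ccc(O[Si](C)(C)C(C)(C)C)cc1)CC2=O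
F6 | step 1 | 1-[2-hydroxy-4-methoxy-6-[(3-methylbut-2-en-1-yl)oxy]phenyl]ethanone | CC(=O)c1c(O)cc(OC)cc1OCC=C(C)C
F7 | step 1 | (E)-3-(dimethylamino)-1-[2-hydroxy-4-methoxy-6-[(3-methylbut-2-en-1-yl)oxy]phenyl]prop-2-en-1-one | CN(C)/C=C/C(=O)c1c(O)cc(OC)cc1OCC=C(C)C
A1 | direct plan | 1-[2-hydroxy-4-methoxy-6-(methoxymethoxy)-3-(3-methylbut-2-en-1-yl)phenyl]ethanone | CC(=O)c1c(O)c(CC=C(C)C)c(OC)cc1OCOC
A2 | direct plan | 4-(methoxymethoxy)benzaldehyde | COCOc1ccc(C=O)cc1
A3 | direct plan | (E)-1-[2-hydroxy-4-methoxy-6-(methoxymethoxy)-3-(3-methylbut-2-en-1-yl)phenyl]-3-[4-(methoxymethoxy)phenyl]prop-2-en-1-one | COCOc1ccc(/C=C/C(=O)c2c(O)c(CC=C(C)C)c(OC)cc2OCOC)cc1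
A4 | direct plan | rac-7-methoxy-5-(methoxymethoxy)-2-[4-(methoxymethoxy)phenyl]-8-(3-methylbut-2-en-1-yl)-2,3-dihydro-4H-chromen-4-one | COc1cc(OCOC)c2c(c1CC=C(C)C)OC(c1ccc(OCOC)cc1)CC2=O
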